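## Retrosynthetic overview

Morinin L (1) is acyclic, so no rings are formed. It has no stereocentres, only three alkenes: angelate Z, 2‑(acyloxymethyl)butenoate Z, and cinnamyl E. The "single enantiomer" instruction is therefore moot.

1. Disconnect the angelate ester of 1 to angelic acid (3) and hydroxy‑ester 2, (E)‑3,4‑dimethoxycinnamyl (Z)‑2‑(hydroxymethyl)but‑2‑enoate.
2. Disconnect the cinnamyl ester of 2 by Pd‑catalysed carbonylation: vinyl iodide 4 + CO + (E)‑3,4‑dimethoxycinnamyl alcohol (5). This step keeps the alkene geometry.
3. Make the (Z)‑vinyl iodide 4, with I cis to CH3, from 2‑butyn‑1‑ol (6) by anti‑hydroalumination then iodination. This sets the unusual angelate‑type geometry, with the ester cis to the C4 methyl.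

Assumption: the 2‑position of the acid unit must carry the ester cis to the CH3, as given by the SMILES. Tiglate‑type routes such as Baylis–Hillman SN2′ give the opposite geometry, so they were rejected.

## Route

**Step 1**
Reactants: 6, 2‑butyn‑1‑ol
Product: 4, (Z)‑2‑iodobut‑2‑en‑1‑ol
Conditions: LiAlH4 (3 equiv)/AlCl3 (1 equiv), Et2O/THF, 0 °C → rt; then I2, –78 → 0 °C
Reagents that add atoms: I2 (II)
Why: AlCl3‑modified hydroalumination of a propargylic alcohol (Corey) adds H and Al trans, with H on C3 and Al on C2. Iodinolysis of the C–Al bond proceeds with retention. I on C2 is therefore trans to H and cis to CH3, giving the Z‑vinyl iodide whose CH2OH is trans to CH3. No stereocentre is formed.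

**Step 2**
Reactants: 4, (Z)‑2‑iodobut‑2‑en‑1‑ol; 5, (E)‑3,4‑dimethoxycinnamyl alcohol (3 equiv)
Product: 2, (E)‑3,4‑dimethoxycinnamyl (Z)‑2‑(hydroxymethyl)but‑2‑enoate
Conditions: Pd(PPh3)4 (5 mol %), Et3N (2 equiv), CO (1 atm), THF, 50 °C
Reagents that add atoms: carbon monoxide, [C-]#[O+]
Why: Pd‑catalysed alkoxycarbonylation of a vinyl iodide (oxidative addition, CO insertion, alcoholysis) occurs with retention of alkene geometry. The CO2R therefore replaces I cis to CH3. Excess primary alcohol outcompetes oligomerisation through the free CH2OH of 4, and the E‑cinnamyl alkene is untouched.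

**Step 3**
Reactants: 2, hydroxy‑ester; 3, angelic acid
Product: 1, Morinin L
Conditions: 3 (1.5 equiv), 2,4,6‑Cl3C6H2COCl, Et3N, THF, rt; then 2 and DMAP, toluene, rt (Yamaguchi esterification)
Reagents that add atoms: none (angelic acid is the reactant that supplies the angeloyl group; the trichlorobenzoyl unit is lost)
Why: Yamaguchi esterification forms a mixed anhydride, and DMAP transfers the angeloyl group selectively to the primary allylic alcohol. Running at room temperature avoids Z→E (angelate→tiglate) isomerisation. The other two esters and alkenes are untouched.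

## Compound list

| No. | Name | SMILES | Role |
|---|---|---|---|
| 1 | Morinin L | C/C=C(/C)C(=O)OC/C(=C/C)C(=O)OC/C=C/c1ccc(OC)c(OC)c1 | target |
| 2 | (E)‑3,4‑dimethoxycinnamyl (Z)‑2‑(hydroxymethyl)but‑2‑enoate | OC/C(=C/C)C(=O)OC/C=C/c1ccc(OC)c(OC)c1 | intermediate |
| 3 | angelic acid ((Z)‑2‑methylbut‑2‑enoic acid) | C/C=C(/C)C(=O)O | starting material |
| 4 | (Z)‑2‑iodobut‑2‑en‑1‑ol | OC/C(I)=C/C | intermediate |
| 5 | (E)‑3,4‑dimethoxycinnamyl alcohol | OC/C=C/c1ccc(OC)c(OC)c1 | starting material |
| 6 | 2‑butyn‑1‑ol | CC#CCO | starting material |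

**Total steps:** 3. **Longest linear sequence:** 3 steps (6 → 4 → 2 → 1).

## Three steps most likely to fail

1. **Step 1 (regio‑ and stereochemistry of hydroalumination).** The 3‑iodo isomer or a mixture may form.
   Fallback: a Z‑selective Horner–Wadsworth–Emmons olefination (Still–Gennari/Ando type) of acetaldehyde with a bis(aryloxy)phosphonoacetate bearing a CH2OTBS group. This gives the Z‑acid unit directly, followed by deprotection and esterification.
2. **Step 2 (Pd carbonylation).** Pd(0) can ionise the product's cinnamyl ester, and the free OH can cause oligomerisation.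
   Fallback: TBS‑protect 4, carbonylate in MeOH, saponify, couple with 5 by EDC/DMAP, then remove TBS with TBAF/AcOH. This is a stepwise esterification with no Pd exposure of the allylic ester.
3. **Step 3 (angelate retention).** Angeloyl activation can isomerise the acid to tigloyl.
   Fallback: a Mitsunobu esterification of 2 with 3 (PPh3/DIAD, 0 °C). The acid is never converted to an acyl electrophile, so the Z geometry is retained.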